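## Structural features

Atom labels used throughout: C1 (oxirane CH2), C2 (oxirane CH), C3 (C, CH3, Cl), C4 (CHBr), C5 (CH2), C6 (CHCl), C7 (C, CH3, Br), C8 (CH2Cl).

The target is an open eight-carbon chain with methyl branches on C3 and C7. One end is closed into a monosubstituted oxirane (O, C1, C2) joined through C2 to the fully substituted C3; there is no other ring. Five halogens and five stereocentres fall into two groups separated only by the C5 methylene: C2 (S), C3 (R) and C4 (R) on one side, C6 (S) and C7 (S) on the other. The two vicinal Br/Cl pairs have opposite regiochemistry. C3–Cl/C4–Br is what ionic bromine chloride gives with a trisubstituted alkene; C6–Cl/C7–Br is the reverse. Fragile points are: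

- the terminal oxirane (acid, nucleophiles) and the tertiary bromide (elimination, ionisation);
- any hydroxyl next to a tertiary chloride, which closes to an epoxide under base;
- β-halo carbonyl intermediates, which lose HX;
- any activated carbon next to a halogen, which invites halonium scrambling.

The real difficulty is the reverse-oriented C6/C7 pair with both centres defined, and after it the control of C2 beside the quaternary C3. The key step turns the scrambling hazard into the solution: the chlorine on the tertiary C7 acts as an internal nucleophile toward an activated C6, and the tertiary character of C7 then directs bromide to that carbon.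

## Logic of the disconnections

21 ⇒ 20. The O–C2 bond of the oxirane is cut, the oxygen staying on C1. An oxygen on C2 would sit beside the tertiary chloride on C3 and could close on it; an oxygen on C1 can only form the wanted ring. The gain is an open-chain precursor in which the oxirane is unmasked last. The demand is an intramolecular displacement at the hindered C2 with clean inversion, so C2 must arrive with the configuration opposite to that in 21.

20 ⇒ 19 ⇒ 14 + 17. The C1–C2 bond is cut (20 and 19 differ by a protecting group). A one-carbon nucleophile carrying protected oxygen adds to an aldehyde whose α-carbon is C3, and the facial preference of this α-chloro aldehyde gives the C2 configuration that the inverting closure needs. The gain is the loss of C1 and of the C2 stereocentre; 17 comes from 15 and 16 by one C–O bond. The demand is face selection by C3 alone and capture of the alkoxide before it attacks C3–Cl.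

14 ⇒ 13. No skeletal bond is cut. The aldehyde is taken back to the primary alcohol, because that hydroxyl is the handle for the next disconnection.

13 ⇒ 12. The C3–Cl and C4–Br bonds are cut to give a Z trisubstituted allylic alcohol. This pair has the natural orientation of bromine chloride addition, and the allylic hydroxyl lets a chiral catalyst choose the face. The gain is two stereocentres and two halogens in one step. The demand is anti addition to an alkene of defined Z geometry, chloride at the tertiary carbon, and catalyst control independent of the distant C6/C7 centres.

12 ⇒ 11 ⇒ 9 + 10. The C3=C4 bond is cut (12 and 11 differ in oxidation level). A Z-selective phosphonate olefination joins the three-carbon unit 10 to the C4 aldehyde. The gain is a five-carbon dihalo aldehyde and a commercial reagent. The demand is high Z selectivity under conditions that a β-chloro aldehyde survives.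

9 ⇒ 8. The C4 carbonyl is traced back to a terminal alkene with one more carbon, which is inert during the halogen chemistry before it. The demand is that the alkene stays a spectator in the preceding step.

8 ⇒ 5. The C6–Cl and C7–Br bonds are cut in the sense of the key step: chlorine returns from C6 to C7 and bromine is replaced by oxygen on C6. No addition to an alkene puts bromine on the tertiary and chlorine on the secondary carbon, but a chlorine already on C7 can deliver itself to C6 and leave C7 open to bromide. The gain is a chlorohydrin with ordinary functionality. The demand is stereospecific double inversion: the bridged ion must form faster than direct substitution and be opened at C7 only.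

5 ⇒ 3 + 4. The C5–C6 bond is cut. Allylation of an aldehyde without α-hydrogen sets C6 and brings in the alkene. The gain is a four-carbon dichloride. The demand is reagent control at C6, because the α-centre distinguishes its faces only by methyl against chloromethyl.

3 ⇒ 2 ⇒ 1. The C7–Cl and C8–Cl bonds are cut (3 and 2 differ in oxidation level). Both chlorines are added to the alkene of an allylic alcohol in one enantioselective step, so no carbon next to the tertiary chloride is activated afterwards. The gain is a commercial four-carbon starting material. The demand is face selection on a very small substrate.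

## Other disconnections considered

Alternative 1: The cut is the C4–C5 bond, made together with a temporary C6–O bond. In the forward sense the nitrile oxide generated from the α-bromo aldoxime A2 (C1–C4, with the C1/C2 diol as an acetonide) by oxime chlorination and loss of HCl adds across the vinyl group of the dichloride A3 (C5–C8), giving the 3,5-disubstituted 2-isoxazoline A1.
- In its favour: it is convergent, joining two halogenated halves of similar size in one step; on this point it is better than the chosen plan, which is linear. The regiochemistry of nitrile oxide additions to monosubstituted alkenes is dependable, and the N–O ring is a masked β-hydroxy ketone carrying the C4 and C6 oxygens.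
- Against it: the new C6 centre must be controlled by the quaternary C7 of A3, whose substituents (Cl, CH3, CH2Cl) differ too little for a confident prediction. A3 is a tertiary allylic chloride and A2 carries a tertiary bromide next to a C=N bond; both ionise easily. Reductive N–O cleavage must spare an α-bromo ketone. After reduction at C4 the molecule still needs two halogen relays (C3 bromine to C4 with chloride capture, C7 chlorine to C6 with bromide capture) on a diol that must be differentiated, and then an acetonide must become the oxirane beside the tertiary C3–Cl.
- Comparison: structurally, A1 holds the whole skeleton earlier than any compound of the chosen plan. Mechanistically, the cycloaddition is better precedented than step 4, but the plan then needs the same unprecedented relay as step 4 and a bromine relay besides, whereas the chosen plan obtains the C3/C4 pair by an addition of natural orientation (step 8). In step count the two are about equal once ring cleavage, reduction, protection and the relays are counted.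

Alternative 2: The cut is the C1–C2 bond and the O–C1 bond of the oxirane. In the forward sense a sulfur ylide transfers methylene to the C2 aldehyde A5, which carries bromine on C3 and silyl ethers on C4 and C6, and the betaine closes to the epoxide A4.
- In its favour: with bromine on C3 in its configuration before the shift, the Cornforth preference of the aldehyde gives the correct C2 centre. The oxirane is made in one step with matched substrate control. Here the alternative is better than the chosen plan, where the same preference is mismatched for direct ring formation and three steps with an inversion (steps 11–13) are spent.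
- Against it: A4 must then survive two triflation/halide relays. An oxirane oxygen one bond from C3 can open the bromonium ion or be opened itself, and the two silyl ethers must be removed one at a time in the right order. The betaine alkoxide on C2 stands next to a tertiary bromide that it can displace. A5 itself needs bromine on the tertiary C3 next to oxygen on C4, a reverse-oriented pattern no easier to make than 5.
- Comparison: structurally, it brings in the most fragile group before the harshest steps, whereas the chosen plan forms it last. Mechanistically, its key step is ordinary and step 4 is not, but it leaves two relays to come where the chosen plan leaves none after step 4. Step economy is about equal.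

Alternative 3: The cut is the C5–C6 bond together with the C4–Br bond. In the forward sense the α-chloro acyl radical from the bromochloroacetyl imide A8 adds to the terminal carbon of the vinyl compound A7, and the resulting C4 radical takes bromine from A8 in a Kharasch chain, giving the imide A6.
- In its favour: a C–C bond and the C4–Br bond form together, with bromine on the internal carbon as radical polarity dictates. C3–Cl, C4–Br and C6–Cl reach their final places without any halogen shift; this equals the chosen plan for the C3/C4 pair and is more direct for C6. The C1–C3 part comes from the chiral pool, which is better than the late construction of C2 in the chosen plan.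
- Against it: C4 is set by atom transfer to an open-chain radical beside the quaternary C3, and C6 by an auxiliary three bonds away, so neither is secure. A7 is a tertiary allylic chloride, and C6–Cl in A6 is α to a carbonyl and can epimerise. Decisively, the tertiary bromide C7 with its methyl and chloromethyl groups must still be built from the imide carbonyl, which brings back the reverse-oriented C6/C7 problem with fewer handles than 5 offers.
- Comparison: structurally, A6 stops at C7 and lacks the hardest centre, which the chosen plan settles first. Mechanistically, a radical chain avoids halonium scrambling, a real merit. In step count it is short as far as A6 and long afterwards, so no net gain is expected.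

Key step: step 4

Assumption: the chiral titanium Schiff-base catalyst of steps 1 and 8 is taken in whichever ligand antipode delivers halogen to the face stated in those steps; both antipodes are made the same way from the enantiomeric amino alcohols.

## Route

Step 1
Reactants: 1 2-methylprop-2-en-1-ol
Product: 2 (2S)-2,3-dichloro-2-methylpropan-1-ol
Conditions: tBuOCl, ClTi(OiPr)3, chiral tridentate Schiff-base ligand (cat.), hexanes, −20 °C
Reagents that add atoms: tert-butyl hypochlorite, CC(C)(C)OCl; chlorotitanium triisopropoxide, CC(C)O[Ti](Cl)(OC(C)C)OC(C)C
Why: Titanium-mediated catalytic enantioselective dichlorination of an allylic alcohol: the alkoxide of 1 binds to the chiral titanium complex, the hypochlorite delivers Cl+ to the terminal carbon and titanium-bound chloride opens the chloronium ion anti at the tertiary carbon. The ligand antipode is chosen to place the tertiary chlorine on the Re face of C2 of 1, which gives the S centre (C7 of the target); both chlorines of the C7/C8 pair are thus in place before any neighbouring carbon has to be activated.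

Step 2
Reactants: 2 (2S)-2,3-dichloro-2-methylpropan-1-ol
Product: 3 (2S)-2,3-dichloro-2-methylpropanal
Conditions: Dess–Martin periodinane, CH2Cl2, 0 °C to rt
Reagents that add atoms: none
Why: Dess–Martin oxidation of a primary alcohol without base, so no alkoxide forms beside the tertiary chloride. The aldehyde has no α-hydrogen, cannot epimerise or lose HCl, and would be used without purification.

Step 3
Reactants: 3 (2S)-2,3-dichloro-2-methylpropanal; 4 allylmagnesium bromide
Product: 5 (2S,3R)-1,2-dichloro-2-methylhex-5-en-3-ol
Conditions: 4, (+)-Ipc2BOMe, Et2O, −78 °C to rt, filtration; then 3, −100 °C; pH 7 buffer, H2O2, MeOH, 0 °C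
Reagents that add atoms: none
Why: Brown allylboration through a chair transition state: the allylborane made from (+)-Ipc2BOMe adds to the Re face of the aldehyde and sets the carbinol centre as R. The α-centre offers only a methyl/chloromethyl difference, so its own Cornforth preference, which points the other way, should be weak and overruled by the reagent. The buffered oxidative work-up avoids the base that would close the chlorohydrin to an epoxide.

Step 4
Reactants: 5 (2S,3R)-1,2-dichloro-2-methylhex-5-en-3-ol
Product: 8 (4S,5S)-5-bromo-4,6-dichloro-5-methylhex-1-ene, via triflate 6 (not isolated), via chloronium ion 7 (not isolated)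
Conditions: Tf2O, 2,6-di-tert-butyl-4-methylpyridine, CH2Cl2/toluene, −78 °C; then Bu4NBr, −78 to −20 °C
Reagents that add atoms: tetrabutylammonium bromide, CCCC[N+](CCCC)(CCCC)CCCC.[Br-]; trifluoromethanesulfonic anhydride, O=S(=O)(OS(=O)(=O)C(F)(F)F)C(F)(F)F (its triflyl group is found in 6 and 7 only)
Why: Proposed new method: triflation of the hindered C6 hydroxyl gives 6, in which the C7–Cl bond can lie anti-periplanar to C6–O; ionisation is then assisted by that chlorine, which closes a transient three-membered chloronium ring (3-exo-tet displacement at C6, inversion) to give ion pair 7 with most of the positive charge on the tertiary C7. Bromide attacks C7 from the face opposite the bridging chlorine (second inversion), so chlorine ends on C6 and bromine on C7, the reverse of ionic BrCl addition. The closest known reaction type is anchimerically assisted substitution of β-chloro sulfonates through chloronium ions, with the 1,2-bromine shift through bromonium ions as its nearest relative. No ring is retained; the chloronium ring is formed and opened in the same flask. Both new centres (C6 S, C7 S) follow from the 2S,3R configuration of 5 by double inversion, so the substrate and not a reagent controls them. The step needs chlorine participation to outrun direct attack of bromide at C6 (slowed by the neopentyl-like position beside quaternary C7), opening of 7 at C6 (disfavoured because C7 carries more charge), collapse to an open tertiary cation (disfavoured by low temperature and a weakly polar medium) and π-participation by the homoallylic alkene (a weaker neighbouring group than an anti chlorine). The triflate is made before bromide is added so that the anhydride is not consumed by the halide.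

Step 5
Reactants: 8 (4S,5S)-5-bromo-4,6-dichloro-5-methylhex-1-ene
Product: 9 (3S,4S)-4-bromo-3,5-dichloro-4-methylpentanal
Conditions: O3, CH2Cl2, −78 °C; then Me2S, −78 °C to rt
Reagents that add atoms: ozone, [O-][O+]=O
Why: Ozonolysis with reductive work-up cleaves the terminal alkene, the only π bond present; the carbon–halogen bonds are inert to ozone. The β-chloro aldehyde would be kept cold and base-free and used at once, because loss of HCl to the enal is its main decomposition path.

Step 6
Reactants: 9 (3S,4S)-4-bromo-3,5-dichloro-4-methylpentanal; 10 ethyl 2-[bis(2,2,2-trifluoroethoxy)phosphoryl]propanoate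
Product: 11 ethyl (2Z,5S,6S)-6-bromo-5,7-dichloro-2,6-dimethylhept-2-enoate
Conditions: 10, KN(SiMe3)2, 18-crown-6, THF, −78 °C; then 9, −78 °C
Reagents that add atoms: none
Why: Still–Gennari variant of the Horner–Wadsworth–Emmons reaction: the electron-poor phosphonate adds irreversibly and eliminates fast, which should give the Z trisubstituted enoate with the ester cis to C5. The phosphonate anion is preformed with a slight deficit of base so that no free amide meets the enolisable aldehyde, and addition at −78 °C should outrun enolisation.

Step 7
Reactants: 11 ethyl (2Z,5S,6S)-6-bromo-5,7-dichloro-2,6-dimethylhept-2-enoate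
Product: 12 (2Z,5S,6S)-6-bromo-5,7-dichloro-2,6-dimethylhept-2-en-1-ol
Conditions: iBu2AlH, CH2Cl2, −78 °C; aq. KNaC4H4O6
Reagents that add atoms: none
Why: 1,2-Reduction of an α,β-unsaturated ester with diisobutylaluminium hydride gives the allylic alcohol without touching the alkyl halides or the alkene geometry.

Step 8
Reactants: 12 (2Z,5S,6S)-6-bromo-5,7-dichloro-2,6-dimethylhept-2-en-1-ol
Product: 13 (2R,3R,5S,6S)-3,6-dibromo-2,5,7-trichloro-2,6-dimethylheptan-1-ol
Conditions: NBS, ClTi(OiPr)3, chiral tridentate Schiff-base ligand (cat.), hexanes/CH2Cl2, −20 °C
Reagents that add atoms: N-bromosuccinimide, O=C1CCC(=O)N1Br; chlorotitanium triisopropoxide, CC(C)O[Ti](Cl)(OC(C)C)OC(C)C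
Why: Titanium-mediated catalytic enantioselective bromochlorination of an allylic alcohol: Br+ is transferred to C4 and titanium-bound chloride opens the bromonium ion anti at the tertiary C3, the natural (Markovnikov) orientation, which is the one needed at this pair. Anti addition to the Z alkene fixes the relative configuration of C3 and C4, and the ligand antipode is chosen to place bromine on the Re face of C4 (chlorine on the Si face of C3), giving 3R,4R in target numbering; the distant C6/C7 centres should have little influence.

Step 9
Reactants: 13 (2R,3R,5S,6S)-3,6-dibromo-2,5,7-trichloro-2,6-dimethylheptan-1-ol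
Product: 14 (2R,3R,5S,6S)-3,6-dibromo-2,5,7-trichloro-2,6-dimethylheptanal
Conditions: Dess–Martin periodinane, CH2Cl2, 0 °C to rt
Reagents that add atoms: none
Why: Dess–Martin oxidation without base; the α-carbon is fully substituted, so neither epimerisation nor β-elimination of bromide is possible, and no alkoxide forms next to the tertiary chloride.

Step 10
Reactants: 15 tributyl(iodomethyl)stannane; 16 (4-methoxyphenyl)methanol
Product: 17 tributyl{[(4-methoxyphenyl)methoxy]methyl}stannane
Conditions: NaH, THF/DMF, 0 °C to rt
Reagents that add atoms: none
Why: Williamson ether synthesis; the alkoxide of 16 displaces iodide from the unhindered primary carbon.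

Step 11
Reactants: 14 (2R,3R,5S,6S)-3,6-dibromo-2,5,7-trichloro-2,6-dimethylheptanal; 17 tributyl{[(4-methoxyphenyl)methoxy]methyl}stannane
Product: 19 (2R,3R,4R,6S,7S)-4,7-dibromo-3,6,8-trichloro-1-[(4-methoxyphenyl)methoxy]-3,7-dimethyloctan-2-yl methanesulfonate, via lithium alkoxide 18 (not isolated)
Conditions: 17, n-BuLi, THF, −78 °C; 14, −78 °C; then MsCl, −78 to −40 °C
Reagents that add atoms: methanesulfonyl chloride, CS(=O)(=O)Cl
Why: Tin–lithium exchange gives the α-alkoxymethyllithium, which adds to the aldehyde under Cornforth (polar Felkin–Anh) control: with C3–Cl anti to C=O the nucleophile passes the C3 methyl group and not the C4 branch, attacks the Re face and sets C2 as R. The alkoxide is sulfonylated in the same flask before it can displace the neighbouring tertiary chloride; the R configuration is the one the inverting ring closure of step 13 requires.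

Step 12
Reactants: 19 (2R,3R,4R,6S,7S)-4,7-dibromo-3,6,8-trichloro-1-[(4-methoxyphenyl)methoxy]-3,7-dimethyloctan-2-yl methanesulfonate
Product: 20 (2R,3R,4R,6S,7S)-4,7-dibromo-3,6,8-trichloro-1-hydroxy-3,7-dimethyloctan-2-yl methanesulfonate
Conditions: DDQ, CH2Cl2/pH 7 buffer, 0 °C to rt
Reagents that add atoms: none
Why: Oxidative cleavage of the 4-methoxybenzyl ether with DDQ in buffered wet dichloromethane is neutral and should leave the mesylate and all carbon–halogen bonds untouched.

Step 13
Reactants: 20 (2R,3R,4R,6S,7S)-4,7-dibromo-3,6,8-trichloro-1-hydroxy-3,7-dimethyloctan-2-yl methanesulfonate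
Product: 21 (2S)-2-[(2R,3R,5S,6S)-3,6-dibromo-2,5,7-trichloro-6-methylheptan-2-yl]oxirane
Conditions: K2CO3, MeOH, 0 °C
Reagents that add atoms: none
Why: Intramolecular Williamson reaction (3-exo-tet): the C1 alkoxide displaces the C2 mesylate with inversion, turning the R centre into the S oxirane carbon of the target. Because the nucleophilic oxygen sits on C1, attack on C3–Cl could only give an oxetane, so the tertiary chloride is not at risk as it would be with an oxygen on C2.

## Compound list

1 | 2-methylprop-2-en-1-ol | C=C(C)CO | starting material
2 | (2S)-2,3-dichloro-2-methylpropan-1-ol | OC[C@](C)(Cl)CCl | intermediate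
3 | (2S)-2,3-dichloro-2-methylpropanal | O=C[C@](C)(Cl)CCl | intermediate
4 | allylmagnesium bromide | C=CC[Mg]Br | starting material
5 | (2S,3R)-1,2-dichloro-2-methylhex-5-en-3-ol | C=CC[C@@H](O)[C@](C)(Cl)CCl | intermediate
6 | (2S,3R)-1,2-dichloro-2-methylhex-5-en-3-yl trifluoromethanesulfonate | C=CC[C@@H](OS(=O)(=O)C(F)(F)F)[C@](C)(Cl)CCl | intermediate
7 | (2R,3S)-2-(chloromethyl)-2-methyl-3-(prop-2-en-1-yl)chloriranium trifluoromethanesulfonate (bridged chloronium ion pair, allyl and chloromethyl cis) | C=CC[C@@H]1[Cl+][C@]1(C)CCl.[O-]S(=O)(=O)C(F)(F)F | intermediate
8 | (4S,5S)-5-bromo-4,6-dichloro-5-methylhex-1-ene | C=CC[C@H](Cl)[C@@](C)(Br)CCl | intermediate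
9 | (3S,4S)-4-bromo-3,5-dichloro-4-methylpentanal | O=CC[C@H](Cl)[C@@](C)(Br)CCl | intermediate
10 | ethyl 2-[bis(2,2,2-trifluoroethoxy)phosphoryl]propanoate | CCOC(=O)C(C)P(=O)(OCC(F)(F)F)OCC(F)(F)F | starting material
11 | ethyl (2Z,5S,6S)-6-bromo-5,7-dichloro-2,6-dimethylhept-2-enoate | CCOC(=O)/C(C)=C\C[C@H](Cl)[C@@](C)(Br)CCl | intermediate
12 | (2Z,5S,6S)-6-bromo-5,7-dichloro-2,6-dimethylhept-2-en-1-ol | OC/C(C)=C\C[C@H](Cl)[C@@](C)(Br)CCl | intermediate
13 | (2R,3R,5S,6S)-3,6-dibromo-2,5,7-trichloro-2,6-dimethylheptan-1-ol | OC[C@@](C)(Cl)[C@H](Br)C[C@H](Cl)[C@@](C)(Br)CCl | intermediate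
14 | (2R,3R,5S,6S)-3,6-dibromo-2,5,7-trichloro-2,6-dimethylheptanal | O=C[C@@](C)(Cl)[C@H](Br)C[C@H](Cl)[C@@](C)(Br)CCl | intermediate
15 | tributyl(iodomethyl)stannane | CCCC[Sn](CCCC)(CCCC)CI | starting material
16 | (4-methoxyphenyl)methanol | COc1ccc(CO)cc1 | starting material
17 | tributyl{[(4-methoxyphenyl)methoxy]methyl}stannane | CCCC[Sn](CCCC)(CCCC)COCc1ccc(OC)cc1 | intermediate
18 | lithium (2R,3R,4R,6S,7S)-4,7-dibromo-3,6,8-trichloro-1-[(4-methoxyphenyl)methoxy]-3,7-dimethyloctan-2-olate | [Li]O[C@H](COCc1ccc(OC)cc1)[C@@](C)(Cl)[C@H](Br)C[C@H](Cl)[C@@](C)(Br)CCl | intermediate
19 | (2R,3R,4R,6S,7S)-4,7-dibromo-3,6,8-trichloro-1-[(4-methoxyphenyl)methoxy]-3,7-dimethyloctan-2-yl methanesulfonate | CS(=O)(=O)O[C@H](COCc1ccc(OC)cc1)[C@@](C)(Cl)[C@H](Br)C[C@H](Cl)[C@@](C)(Br)CCl | intermediate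
20 | (2R,3R,4R,6S,7S)-4,7-dibromo-3,6,8-trichloro-1-hydroxy-3,7-dimethyloctan-2-yl methanesulfonate | CS(=O)(=O)O[C@H](CO)[C@@](C)(Cl)[C@H](Br)C[C@H](Cl)[C@@](C)(Br)CCl | intermediate
21 | (2S)-2-[(2R,3R,5S,6S)-3,6-dibromo-2,5,7-trichloro-6-methylheptan-2-yl]oxirane | C[C@](Cl)([C@H](Br)C[C@H](Cl)[C@@](C)(Br)CCl)[C@@H]1CO1 | target

## Step count and least certain steps

Total: 13 steps. Longest linear sequence: 12 steps (steps 1–9 and 11–13); step 10 is a one-step side branch.

Step 4 (key step, proposed new method). Most likely to go wrong: capture of the bridged ion by bromide at C6 instead of C7, which returns bromine to the secondary carbon with retention; loss of configuration at C7 through an open tertiary cation; elimination from the triflate; or participation of the homoallylic alkene in place of chlorine. These compete because chlorine is only a moderate neighbouring group and the chloromethyl group reduces the cation-stabilising power of C7. A fallback made only of known reaction types would set out from 5 and return at 8: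
- Aqueous NaOH in ether closes the chlorohydrin, with inversion at C7, to (2R,3R)-2-(chloromethyl)-2-methyl-3-(prop-2-en-1-yl)oxirane F1.
- LiCl and AcOH in THF open this trisubstituted epoxide at the less substituted C6 with inversion, giving (2S,3S)-1,3-dichloro-2-methylhex-5-en-2-ol F2.
- Concentrated HBr in CH2Cl2 at low temperature replaces the tertiary hydroxyl by bromine with retention, the classical outcome when a β-halogen bridges the developing cation, giving 8.

The fallback removes the uncertainty of the triflate ionisation at a hindered secondary carbon, not that of where bromide opens the bridged ion.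

Step 1. Most likely to go wrong: insufficient enantiofacial discrimination, because the substrate is very small and the catalyst must tell a methyl group from a hydrogen-bearing terminus. The fallback sets out from 1 and returns at 5:
- Cl2 (or Et4NCl3) in CH2Cl2 gives racemic 2,3-dichloro-2-methylpropan-1-ol F3.
- Dess–Martin oxidation gives racemic 2,3-dichloro-2-methylpropanal F4.
- The allylboration of step 3 then converts the two enantiomers mainly into 5 and its C2 epimer (2R,3R)-1,2-dichloro-2-methylhex-5-en-3-ol F5, which are diastereomers and separable by chromatography.

The cost is half the material, and the enantiomeric purity of 5 then rests on the allylboration alone.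

Step 3. Most likely to go wrong: erosion of facial selectivity, because reagent preference (Re) and the weak Cornforth preference of the aldehyde (Si) are opposed and the aldehyde is hindered. The fallback sets out from 5 obtained as a mixture with its C3 epimer (2S,3S)-1,2-dichloro-2-methylhex-5-en-3-ol F6 and returns at 5:
- Dess–Martin oxidation of the mixture gives (2S)-1,2-dichloro-2-methylhex-5-en-3-one F7.
- Corey–Bakshi–Shibata reduction with the (S)-oxazaborolidine and catecholborane in toluene at −78 °C then gives the 3R alcohol.

In the reduction, catalyst control (tertiary α-carbon as the large group) and the Felkin–Anh preference (hydride anti to C–Cl, past the methyl group) both lead to 3R. Migration of the β,γ-double bond into conjugation is the point to watch, so the ketone would be handled cold and without base.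

Step 6. Most likely to go wrong: enolisation of the β-chloro aldehyde and loss of HCl before olefination, or a lower Z preference than usual because of the branched, halogenated chain. The fallback sets out from 9 and returns at 12 without exposing the aldehyde to base:
- Ramirez olefination (CBr4, PPh3, CH2Cl2, 0 °C) gives (4S,5S)-1,1,5-tribromo-4,6-dichloro-5-methylhex-1-ene F8.
- Trans-selective Negishi monomethylation (MeZnCl, PdCl2(DPEphos), THF) replaces the bromine trans to the chain, giving (2Z,5S,6S)-2,6-dibromo-5,7-dichloro-6-methylhept-2-ene F9.
- Stille coupling with Bu3SnCH2OH (Pd(PPh3)4, dioxane) puts the hydroxymethyl group cis to the chain and gives 12 directly.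

Step 8. Most likely to go wrong: addition to the wrong alkene face, delivery of chloride to C4 instead of C3 by the titanium-bound alkoxide, or halogen scrambling to dibromide and dichloride. The Z trisubstituted 2-methyl allylic alcohol is a demanding member of the substrate class. The fallback sets out from 12 and returns at 13: ligand-free ionic addition of bromine chloride from Bu4NBrCl2 in CH2Cl2 at 0 °C is anti and Markovnikov but has no facial control, and 13 would be separated by chromatography from the other anti adduct, (2S,3S,5S,6S)-3,6-dibromo-2,5,7-trichloro-2,6-dimethylheptan-1-ol F10.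

Step 11. Most likely to go wrong: low facial selectivity in the addition, because only C3 controls it; bromine–lithium exchange at C4 or C7; or attack of the alkoxide on C3–Cl before sulfonylation. The later closure at the hindered C2 (step 13) may also be slow. The fallback sets out from 14, returns at 21, and bypasses steps 11–13:
- Wittig methylenation (Ph3PCH3Br, KN(SiMe3)2, THF, −78 °C) gives (3R,4R,6S,7S)-4,7-dibromo-3,6,8-trichloro-3,7-dimethyloct-1-ene F11.
- Epoxidation with dimethyldioxirane in acetone gives 21 together with its C2 epimer (2R)-2-[(2R,3R,5S,6S)-3,6-dibromo-2,5,7-trichloro-6-methylheptan-2-yl]oxirane F12.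
- Jacobsen hydrolytic kinetic resolution, with the antipode of the cobalt acetate complex of N,N'-bis(3,5-di-tert-butylsalicylidene)cyclohexane-1,2-diamine, (salen)Co(OAc), that hydrolyses F12, converts it into (2R,3R,4R,6S,7S)-4,7-dibromo-3,6,8-trichloro-3,7-dimethyloctane-1,2-diol F13 and leaves 21.

The cost is the loss of the epimer.

## Further compounds

F1 | step 4 | (2R,3R)-2-(chloromethyl)-2-methyl-3-(prop-2-en-1-yl)oxirane | C=CC[C@H]1O[C@@]1(C)CCl
F2 | step 4 | (2S,3S)-1,3-dichloro-2-methylhex-5-en-2-ol | C=CC[C@H](Cl)[C@@](C)(O)CCl
F3 | step 1 | racemic 2,3-dichloro-2-methylpropan-1-ol | OCC(C)(Cl)CCl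
F4 | step 1 | racemic 2,3-dichloro-2-methylpropanal | O=CC(C)(Cl)CCl
F5 | step 1 | (2R,3R)-1,2-dichloro-2-methylhex-5-en-3-ol | C=CC[C@@H](O)[C@@](C)(Cl)CCl
F6 | step 3 | (2S,3S)-1,2-dichloro-2-methylhex-5-en-3-ol | C=CC[C@H](O)[C@](C)(Cl)CCl
F7 | step 3 | (2S)-1,2-dichloro-2-methylhex-5-en-3-one | C=CCC(=O)[C@](C)(Cl)CCl
F8 | step 6 | (4S,5S)-1,1,5-tribromo-4,6-dichloro-5-methylhex-1-ene | BrC(Br)=CC[C@H](Cl)[C@@](C)(Br)CCl
F9 | step 6 | (2Z,5S,6S)-2,6-dibromo-5,7-dichloro-6-methylhept-2-ene | C/C(Br)=C/C[C@H](Cl)[C@@](C)(Br)CCl
F10 | step 8 | (2S,3S,5S,6S)-3,6-dibromo-2,5,7-trichloro-2,6-dimethylheptan-1-ol | OC[C@](C)(Cl)[C@@H](Br)C[C@H](Cl)[C@@](C)(Br)CCl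
F11 | step 11 | (3R,4R,6S,7S)-4,7-dibromo-3,6,8-trichloro-3,7-dimethyloct-1-ene | C=C[C@@](C)(Cl)[C@H](Br)C[C@H](Cl)[C@@](C)(Br)CCl
F12 | step 11 | (2R)-2-[(2R,3R,5S,6S)-3,6-dibromo-2,5,7-trichloro-6-methylheptan-2-yl]oxirane | C[C@](Cl)([C@H](Br)C[C@H](Cl)[C@@](C)(Br)CCl)[C@H]1CO1
F13 | step 11 | (2R,3R,4R,6S,7S)-4,7-dibromo-3,6,8-trichloro-3,7-dimethyloctane-1,2-diol | C[C@](Cl)([C@H](Br)C[C@H](Cl)[C@@](C)(Br)CCl)[C@H](O)CO
A1 | alternative 1 | (5R)-3-{(1R)-1-bromo-1-[(4S)-2,2-dimethyl-1,3-dioxolan-4-yl]ethyl}-5-[(2S)-1,2-dichloropropan-2-yl]-4,5-dihydro-1,2-oxazole | C[C@@](Br)(C1=NO[C@H](C1)[C@](C)(Cl)CCl)[C@@H]2COC(C)(C)O2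
A2 | alternative 1 | (2R)-2-bromo-2-[(4S)-2,2-dimethyl-1,3-dioxolan-4-yl]propanal oxime | ON=C[C@@](C)(Br)[C@@H]1COC(C)(C)O1
A3 | alternative 1 | (3S)-3,4-dichloro-3-methylbut-1-ene | C=C[C@](C)(Cl)CCl
A4 | alternative 2 | (2S)-2-{(2S,3S,5R,6S)-2-bromo-5-[(tert-butyldimethylsilyl)oxy]-6,7-dichloro-6-methyl-3-[(triethylsilyl)oxy]heptan-2-yl}oxirane | C[C@@](Br)([C@@H](O[Si](CC)(CC)CC)C[C@@H](O[Si](C)(C)C(C)(C)C)[C@](C)(Cl)CCl)[C@@H]1CO1
A5 | alternative 2 | (2R,3S,5R,6S)-2-bromo-5-[(tert-butyldimethylsilyl)oxy]-6,7-dichloro-2,6-dimethyl-3-[(triethylsilyl)oxy]heptanal | O=C[C@](C)(Br)[C@@H](O[Si](CC)(CC)CC)C[C@@H](O[Si](C)(C)C(C)(C)C)[C@](C)(Cl)CCl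
A6 | alternative 3 | (4R)-4-benzyl-3-{(2S,4R,5R)-4-bromo-2,5-dichloro-5-[(4S)-2,2-dimethyl-1,3-dioxolan-4-yl]hexanoyl}-1,3-oxazolidin-2-one | C[C@](Cl)([C@H](Br)C[C@H](Cl)C(=O)N1C(=O)OC[C@H]1Cc1ccccc1)[C@@H]2COC(C)(C)O2
A7 | alternative 3 | (4S)-4-[(2S)-2-chlorobut-3-en-2-yl]-2,2-dimethyl-1,3-dioxolane | C=C[C@](C)(Cl)[C@@H]1COC(C)(C)O1
A8 | alternative 3 | (4R)-4-benzyl-3-(bromochloroacetyl)-1,3-oxazolidin-2-one | O=C(C(Cl)Br)N1C(=O)OC[C@H]1Cc1ccccc1
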